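Assumption: all four starting materials, including the two O-benzylated benzaldehydes, are catalogue compounds and are bought. The route is designed from known reaction classes and has not been run.

**Retrosynthetic overview** (locants: C-1 lactone C=O, C-3 trihydroxyphenyl carbon, C-3a, C-4 CH2, C-6 dihydroxyphenyl carbon, C-6a)
1. Target ⇐ its pentabenzyl ether by hydrogenolysis; all phenols are carried as benzyl ethers.
2. THF ring (O-5–C-6 bond) ⇐ SN1 closure of the CH2OH onto a benzylic carbinol. The target lactone ⇐ acyl shift (translactonisation) from an isomeric butyrolactone once the C-3 oxygen is unmasked.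
3. C-6a–C-6 bond ⇐ trans-selective lithium aldol of a 4-substituted butyrolactone with 3,4-bis(benzyloxy)benzaldehyde.
4. C-3/C-3a ⇐ Evans syn-aldol of a mono-tert-butyl succinate imide with 3,4,5-tris(benzyloxy)benzaldehyde, then O-silylation and reductive auxiliary removal/lactonisation.
5. Ring order: temporary lactone closed on CH2–O ("ring 1") → target lactone closed on the benzylic O ("ring 2") → tetrahydrofuran last.

**Route**

Step 1
Reactants: 1 (S)-4-benzyl-1,3-oxazolidin-2-one; 2 4-tert-butoxy-4-oxobutanoic acid (mono-tert-butyl succinate)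
Product: 4 tert-butyl 4-[(4S)-4-benzyl-2-oxo-1,3-oxazolidin-3-yl]-4-oxobutanoate, via mixed pivalic anhydride 3 (not isolated)
Conditions: 2, PivCl, Et3N, THF, −20 °C; then LiCl, 1, −20 °C → rt
Reagents that add atoms: none
Why: N-acylation of the oxazolidinone through a mixed pivalic anhydride, which is attacked at the unhindered succinyl carbonyl; no stereocentre is touched.

Step 2
Reactants: 4 tert-butyl 4-[(4S)-4-benzyl-2-oxo-1,3-oxazolidin-3-yl]-4-oxobutanoate; 5 3,4,5-tris(benzyloxy)benzaldehyde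
Product: 8 tert-butyl (3S,4S)-3-{[(4S)-4-benzyl-2-oxo-1,3-oxazolidin-3-yl]carbonyl}-4-hydroxy-4-[3,4,5-tris(benzyloxy)phenyl]butanoate, via (Z)-dibutylboron enolate 6 (not isolated), via dibutylboron aldolate 7 (not isolated)
Conditions: Bu2BOTf, i-Pr2NEt, CH2Cl2, −78 → 0 °C; 5, −78 → 0 °C; pH 7 buffer, MeOH, 30% H2O2, 0 °C
Reagents that add atoms: none
Why: Evans syn-aldol through the Z-boron enolate and a Zimmerman–Traxler chair, the aldehyde adding to the enolate face away from the auxiliary benzyl group, which sets the future C-3 (S) and C-3a together as the (3S,4S) "Evans syn" adduct; the tert-butyl ester keeps the adduct from lactonising.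

Step 3
Reactants: 8 the syn-aldol adduct
Product: 9 tert-butyl (3S,4S)-3-{[(4S)-4-benzyl-2-oxo-1,3-oxazolidin-3-yl]carbonyl}-4-[(tert-butyldimethylsilyl)oxy]-4-[3,4,5-tris(benzyloxy)phenyl]butanoate
Conditions: TBSOTf, 2,6-lutidine, CH2Cl2, −78 → 0 °C
Reagents that add atoms: tert-butyldimethylsilyl triflate (TBSOTf), CC(C)(C)[Si](C)(C)OS(=O)(=O)C(F)(F)F
Why: O-silylation blocks the benzylic oxygen so that the next lactone must close on the primary alcohol and the later enolate chemistry is clean; low temperature spares the tert-butyl ester.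

Step 4
Reactants: 9 the silyl ether
Product: 11 (4R)-4-{(S)-[(tert-butyldimethylsilyl)oxy][3,4,5-tris(benzyloxy)phenyl]methyl}oxolan-2-one (ring-1 lactone), via hydroxy ester 10 (not isolated)
Conditions: LiBH4, H2O (1 equiv), Et2O–THF, 0 °C; then crude, p-TsOH·H2O (5 mol%), CH2Cl2, rt
Reagents that add atoms: none
Why: chemoselective borohydride reduction of the imide carbonyl releases the auxiliary and gives the primary alcohol, which lactonises onto the tert-butyl ester under acid catalysis; both stereocentres are untouched.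

Step 5
Reactants: 11 the ring-1 lactone; 12 3,4-bis(benzyloxy)benzaldehyde
Product: 15 (3S,4R)-3-{[3,4-bis(benzyloxy)phenyl](hydroxy)methyl}-4-{(S)-[(tert-butyldimethylsilyl)oxy][3,4,5-tris(benzyloxy)phenyl]methyl}oxolan-2-one (carbinol epimers), via lithium enolate 13 (not isolated), via lithium aldolate 14 (not isolated)
Conditions: LDA, THF, −78 °C; 12, −78 °C; AcOH quench at −78 °C
Reagents that add atoms: none
Why: lithium enolate aldol addition in which the aldehyde adds anti to the bulky C-4 substituent, setting the future C-6a as the trans-3,4 lactone; the carbinol configuration is uncontrolled and is erased in step 6.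

Step 6
Reactants: 15 the aldol product
Product: 18 (3S,3aR,6S,6aS)-6-[3,4-bis(benzyloxy)phenyl]-3-[3,4,5-tris(benzyloxy)phenyl]tetrahydro-1H,3H-furo[3,4-c]furan-1-one, via ring-1 hydroxy lactone 16 (not isolated), via ring-2 diol 17 (not isolated)
Conditions: TBAF, THF, 0 °C; AcOH quench; then crude, CSA (0.2 equiv), CH2Cl2, 0 °C → rt
Reagents that add atoms: none
Why: fluoride desilylation frees the benzylic alkoxide, which translactonises to the trans-4,5 lactone and thereby turns the trans-3,4 relation of ring 1 into a cis relation of CH2OH and carbinol; CSA then ionises the electron-rich benzylic alcohol and SN1 cycloetherification by the CH2OH gives the cis-fused bicycle with the aryl on the convex face (6S) from either carbinol epimer.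

Step 7
Reactants: 18 the pentabenzyl furofuranone
Product: 19 (3S,3aR,6S,6aS)-6-(3,4-dihydroxyphenyl)-3-(3,4,5-trihydroxyphenyl)tetrahydro-1H,3H-furo[3,4-c]furan-1-one (target)
Conditions: H2 (1 atm), 10% Pd/C, EtOAc–THF, rt, stopped after 5 equiv H2
Reagents that add atoms: none
Why: catalytic hydrogenolysis cleaves the five aryl benzyl ethers faster than the secondary benzylic C–O bonds of the bicycle under neutral, aprotic, 1 atm conditions, and no stereocentre is involved.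

**Compound list**

1 | (S)-4-benzyl-1,3-oxazolidin-2-one | O=C1N[C@@H](Cc2ccccc2)CO1 | starting material
2 | 4-tert-butoxy-4-oxobutanoic acid | OC(=O)CCC(=O)OC(C)(C)C | starting material
3 | 4-tert-butoxy-4-oxobutanoic pivalic anhydride | CC(C)(C)C(=O)OC(=O)CCC(=O)OC(C)(C)C | intermediate (not isolated)
4 | tert-butyl 4-[(4S)-4-benzyl-2-oxo-1,3-oxazolidin-3-yl]-4-oxobutanoate | CC(C)(C)OC(=O)CCC(=O)N1[C@@H](Cc2ccccc2)COC1=O | intermediate
5 | 3,4,5-tris(benzyloxy)benzaldehyde | O=Cc1cc(OCc2ccccc2)c(OCc2ccccc2)c(OCc2ccccc2)c1 | starting material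
6 | (Z)-dibutylboron enolate of 4 | CCCCB(CCCC)O/C(=C\CC(=O)OC(C)(C)C)N1[C@@H](Cc2ccccc2)COC1=O | intermediate (not isolated)
7 | O-dibutylboryl aldolate of 8 | CCCCB(CCCC)O[C@H](c1cc(OCc2ccccc2)c(OCc2ccccc2)c(OCc2ccccc2)c1)[C@H](CC(=O)OC(C)(C)C)C(=O)N1[C@@H](Cc2ccccc2)COC1=O | intermediate (not isolated)
8 | tert-butyl (3S,4S)-3-{[(4S)-4-benzyl-2-oxo-1,3-oxazolidin-3-yl]carbonyl}-4-hydroxy-4-[3,4,5-tris(benzyloxy)phenyl]butanoate | O[C@H](c1cc(OCc2ccccc2)c(OCc2ccccc2)c(OCc2ccccc2)c1)[C@H](CC(=O)OC(C)(C)C)C(=O)N1[C@@H](Cc2ccccc2)COC1=O | intermediate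
9 | tert-butyl (3S,4S)-3-{[(4S)-4-benzyl-2-oxo-1,3-oxazolidin-3-yl]carbonyl}-4-[(tert-butyldimethylsilyl)oxy]-4-[3,4,5-tris(benzyloxy)phenyl]butanoate | CC(C)(C)[Si](C)(C)O[C@H](c1cc(OCc2ccccc2)c(OCc2ccccc2)c(OCc2ccccc2)c1)[C@H](CC(=O)OC(C)(C)C)C(=O)N1[C@@H](Cc2ccccc2)COC1=O | intermediate
10 | tert-butyl (3R,4S)-4-[(tert-butyldimethylsilyl)oxy]-3-(hydroxymethyl)-4-[3,4,5-tris(benzyloxy)phenyl]butanoate | CC(C)(C)[Si](C)(C)O[C@H](c1cc(OCc2ccccc2)c(OCc2ccccc2)c(OCc2ccccc2)c1)[C@H](CC(=O)OC(C)(C)C)CO | intermediate (not isolated)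
11 | (4R)-4-{(S)-[(tert-butyldimethylsilyl)oxy][3,4,5-tris(benzyloxy)phenyl]methyl}oxolan-2-one | CC(C)(C)[Si](C)(C)O[C@H](c1cc(OCc2ccccc2)c(OCc2ccccc2)c(OCc2ccccc2)c1)[C@H]1COC(=O)C1 | intermediate
12 | 3,4-bis(benzyloxy)benzaldehyde | O=Cc1ccc(OCc2ccccc2)c(OCc2ccccc2)c1 | starting material
13 | lithium enolate of 11 | [Li+].CC(C)(C)[Si](C)(C)O[C@H](c1cc(OCc2ccccc2)c(OCc2ccccc2)c(OCc2ccccc2)c1)[C@H]1COC([O-])=C1 | intermediate (not isolated)
14 | lithium aldolate of 15 (carbinol centre undefined) | [Li+].[O-]C(c1ccc(OCc2ccccc2)c(OCc2ccccc2)c1)[C@H]1C(=O)OC[C@@H]1[C@H](O[Si](C)(C)C(C)(C)C)c1cc(OCc2ccccc2)c(OCc2ccccc2)c(OCc2ccccc2)c1 | intermediate (not isolated)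
15 | (3S,4R)-3-{[3,4-bis(benzyloxy)phenyl](hydroxy)methyl}-4-{(S)-[(tert-butyldimethylsilyl)oxy][3,4,5-tris(benzyloxy)phenyl]methyl}oxolan-2-one (carbinol epimers, centre left open) | OC(c1ccc(OCc2ccccc2)c(OCc2ccccc2)c1)[C@H]1C(=O)OC[C@@H]1[C@H](O[Si](C)(C)C(C)(C)C)c1cc(OCc2ccccc2)c(OCc2ccccc2)c(OCc2ccccc2)c1 | intermediate
16 | (3S,4R)-3-{[3,4-bis(benzyloxy)phenyl](hydroxy)methyl}-4-{(S)-hydroxy[3,4,5-tris(benzyloxy)phenyl]methyl}oxolan-2-one (formed as its alkoxide) | OC(c1ccc(OCc2ccccc2)c(OCc2ccccc2)c1)[C@H]1C(=O)OC[C@@H]1[C@H](O)c1cc(OCc2ccccc2)c(OCc2ccccc2)c(OCc2ccccc2)c1 | intermediate (not isolated)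
17 | (3S,4R,5S)-3-{[3,4-bis(benzyloxy)phenyl](hydroxy)methyl}-4-(hydroxymethyl)-5-[3,4,5-tris(benzyloxy)phenyl]oxolan-2-one | O=C1O[C@H](c2cc(OCc3ccccc3)c(OCc3ccccc3)c(OCc3ccccc3)c2)[C@@H](CO)[C@H]1C(O)c1ccc(OCc2ccccc2)c(OCc2ccccc2)c1 | intermediate (not isolated)
18 | (3S,3aR,6S,6aS)-6-[3,4-bis(benzyloxy)phenyl]-3-[3,4,5-tris(benzyloxy)phenyl]tetrahydro-1H,3H-furo[3,4-c]furan-1-one | O=C1O[C@H](c2cc(OCc3ccccc3)c(OCc3ccccc3)c(OCc3ccccc3)c2)[C@H]2CO[C@H](c3ccc(OCc4ccccc4)c(OCc4ccccc4)c3)[C@@H]12 | intermediate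
19 | (3S,3aR,6S,6aS)-6-(3,4-dihydroxyphenyl)-3-(3,4,5-trihydroxyphenyl)tetrahydro-1H,3H-furo[3,4-c]furan-1-one | O=C1O[C@H](c2cc(O)c(O)c(O)c2)[C@H]2CO[C@H](c3ccc(O)c(O)c3)[C@@H]12 | target

**Totals**

Total step count: 7. Longest linear sequence: 7 steps (1/2 → 19).

**Three steps most likely to fail**

Step 5 (lithium aldol; risk: retro-aldol or low conversion with the electron-rich aldehyde). The fallback sets out from 11 and changes to a Lewis-acid aldol. LDA then TMSCl (THF, −78 °C) gives the trimethylsilyl ketene acetal F1. This is combined with 12 and BF3·OEt2 in CH2Cl2 at −78 °C (Mukaiyama aldol, irreversible and non-basic, again anti to the C-4 substituent). Aqueous work-up removes the O-silyl group and the route is rejoined at 15.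

Step 6 (desilylation/translactonisation/SN1 closure; risk: dehydration of the β-hydroxy lactone to the α-arylidene lactone, retro-aldol under fluoride, or an exo/endo mixture at C-6). The fallback sets out from 11 and avoids the carbinol altogether. LDA, then bought 3,4-bis(benzyloxy)benzyl chloride with NaI, gives the trans-benzylated lactone F2. TBAF removes the silyl group, the alkoxide of the ring-1 hydroxy lactone F3 translactonises, and the ring-2 hydroxymethyl lactone F4 is isolated. DDQ (CH2Cl2, molecular sieves, 0 °C → rt) then oxidises the electron-rich benzylic CH2 to the cation only after the CH2OH is in place, and oxidative C–H etherification rejoins the route at 18.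

Step 7 (global hydrogenolysis; risk: cleavage of the benzylic lactone C–O bond, less likely the benzylic ether). The fallback sets out from 15, which has no benzylic ester, and reverses the order of deprotection and ring formation. H2, Pd/C in EtOAc–THF gives the silylated pentaphenol F5. HF·pyridine in THF gives the desilylated ring-1 lactone F6, and CSA in MeCN brings about translactonisation to the ring-2 diol F7 and closure directly to the target 19, in acidic medium throughout so that the catechol and pyrogallol units are not oxidised.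

**Further compounds**

F1 | step 5 | tert-butyl(dimethyl){(S)-[(3R)-5-(trimethylsilyloxy)-2,3-dihydrofuran-3-yl][3,4,5-tris(benzyloxy)phenyl]methoxy}silane | CC(C)(C)[Si](C)(C)O[C@H](c1cc(OCc2ccccc2)c(OCc2ccccc2)c(OCc2ccccc2)c1)[C@H]1COC(O[Si](C)(C)C)=C1
F2 | step 6 | (3R,4R)-3-[3,4-bis(benzyloxy)benzyl]-4-{(S)-[(tert-butyldimethylsilyl)oxy][3,4,5-tris(benzyloxy)phenyl]methyl}oxolan-2-one | C(c1ccc(OCc2ccccc2)c(OCc2ccccc2)c1)[C@H]1C(=O)OC[C@@H]1[C@H](O[Si](C)(C)C(C)(C)C)c1cc(OCc2ccccc2)c(OCc2ccccc2)c(OCc2ccccc2)c1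
F3 | step 6 | (3R,4R)-3-[3,4-bis(benzyloxy)benzyl]-4-{(S)-hydroxy[3,4,5-tris(benzyloxy)phenyl]methyl}oxolan-2-one | C(c1ccc(OCc2ccccc2)c(OCc2ccccc2)c1)[C@H]1C(=O)OC[C@@H]1[C@H](O)c1cc(OCc2ccccc2)c(OCc2ccccc2)c(OCc2ccccc2)c1
F4 | step 6 | (3R,4R,5S)-3-[3,4-bis(benzyloxy)benzyl]-4-(hydroxymethyl)-5-[3,4,5-tris(benzyloxy)phenyl]oxolan-2-one | O=C1O[C@H](c2cc(OCc3ccccc3)c(OCc3ccccc3)c(OCc3ccccc3)c2)[C@@H](CO)[C@H]1Cc1ccc(OCc2ccccc2)c(OCc2ccccc2)c1
F5 | step 7 | (3S,4R)-3-[(3,4-dihydroxyphenyl)(hydroxy)methyl]-4-{(S)-[(tert-butyldimethylsilyl)oxy](3,4,5-trihydroxyphenyl)methyl}oxolan-2-one (carbinol epimers) | OC(c1ccc(O)c(O)c1)[C@H]1C(=O)OC[C@@H]1[C@H](O[Si](C)(C)C(C)(C)C)c1cc(O)c(O)c(O)c1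
F6 | step 7 | (3S,4R)-3-[(3,4-dihydroxyphenyl)(hydroxy)methyl]-4-[(S)-hydroxy(3,4,5-trihydroxyphenyl)methyl]oxolan-2-one | OC(c1ccc(O)c(O)c1)[C@H]1C(=O)OC[C@@H]1[C@H](O)c1cc(O)c(O)c(O)c1
F7 | step 7 | (3S,4R,5S)-3-[(3,4-dihydroxyphenyl)(hydroxy)methyl]-4-(hydroxymethyl)-5-(3,4,5-trihydroxyphenyl)oxolan-2-one | O=C1O[C@H](c2cc(O)c(O)c(O)c2)[C@@H](CO)[C@H]1C(O)c1ccc(O)c(O)c1
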